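Atom labels used throughout: chroman O1, C2, C3, C4, C4a, C5–C8, C8a; side chain from C2 outward C1'–C6'; cyclohexene ring C1''–C6''. Compound numbers 1–18 are those of the steps and the compound list.

## The problem

The target 18 is a chroman-6-ol: a benzene ring fused to a dihydropyran ring (O1, C2, C3, C4, C4a, C8a). Its only stereocentre is C2 (R), a carbon without hydrogen that carries O1, a methyl group, C3 and the side chain. No second stereocentre can relay configuration, so C2 must be set by a reagent or catalyst. The side chain starts at C2 with a (1'E,3'E)-diene, C1'H=C2'H–C3'H=C4'(CH3), runs through C5'H2–C6'H2 and ends in a 2,6,6-trimethylcyclohex-1-enyl ring with a tetrasubstituted C1''=C2'' bond. Two alkene geometries must be controlled, and the trisubstituted C3'=C4' is the harder one. Any junction of chain and aryl part between C3 and C3' lies next to the stereocentre or next to an alkene of defined geometry.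

The sensitive groups are these:
- The O1–C2 bond is a tertiary, dienylic aryl ether that ionises to a pentadienyl cation under acid (racemisation, ring opening).
- The tetrasubstituted ring alkene migrates in strong acid, and the diene can isomerise or undergo cycloaddition.
- The free 6-hydroxychroman is a hydroquinone monoether and is oxidised to a quinone.

The feature the plan exploits: C2 is at once the carbon bound to O1 (six atoms from the phenol oxygen along O1–C8a–C4a–C4–C3–C2), a carbon without hydrogen, and the allylic terminus of C1'=C2'–C3'=C4'. If C2=C1' is an alkene and C2' a CH2 group, adding O1 and palladium across C2=C1' leaves palladium on C1' with β-hydrogens only on C2'. The pyran ring, the stereocentre and the conjugated E,E-diene can then arise in one operation, and the geometry of the precursor C2=C1' alkene does not matter.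

## Retrosynthesis

18 ⇒ 17. The O–Si bond at the C6 oxygen is cut. The silyl group is needed because a free hydroquinone would be oxidised by the quinone oxidant of the key step. Fluoride cleavage is chosen because it is neither acidic nor oxidative, which the dienylic O1–C2 ether and the phenol require.

17 ⇒ 15 (key disconnection). The O1–C2 bond is cut, and the C1'=C2' double bond is traded for a C2=C1' double bond plus one hydrogen on O1 and one on C2'.
- Against cutting C1'=C2' (olefination) or O1–C8a (aryl ether from a preformed tertiary alcohol): both leave the stereocentre to be bought in a separate sequence.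
- Against an allylic substitution at C2 with the diene in place: it cannot be catalyst-controlled (Alternative 2).
- Gain in simplicity: 15 is acyclic at the pyran, achiral, and tolerates either geometry at C2=C1'.
- Demand on the forward reaction: enantioface-selective oxypalladation at C2 (via 16), β-hydride elimination toward C2' only, and an oxidant that spares the silyl-blocked phenol.

15 ⇒ 12 + 8. The C2=C1' double bond is cut by a Wittig reaction between the methyl ketone 12 (as phenolate 14) and the ylide 13 made from phosphonium salt 8. This is the one alkene in the route whose geometry is irrelevant, so the usual weakness of ylide–ketone olefination costs nothing. Cutting C2'–C3' instead (alkenyl–allyl coupling) would need a geometry-defined allylic electrophile and a second phenol protecting group. The fragments are of similar size (C10 aryl ketone, C16 chain).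

8 ⇒ 7 ⇒ 6 ⇒ 3. The C–P and C–I bonds are functional-group changes. In 6 the C2'–C3' bond and the C4'–CH3 bond are cut back to the terminal alkyne 3. Syn-methylalumination (alane 4) followed by hydroxyethylation of the alkenyl–aluminium bond (alanate 5) sets C3'=C4' as E by mechanism. This is preferred to a carbonyl olefination of 1, which gives a geometrical mixture that would have to be separated.

3 ⇒ 1. The alkyne is taken back to the methyl ketone of dihydro-β-ionone 1 (via enol phosphate 2). The ketone supplies C3' and C4', and 1 already contains C5', C6' and the complete cyclohexene ring, so the tetrasubstituted alkene is never made.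

12 ⇒ 11 ⇒ 10 ⇒ 9. The C3–C4 single bond is taken back to the enone double bond of 11, which is cut by a stabilised-ylide olefination of aldehyde 10. The O–Si bond of 10 is cut to 2,5-dihydroxybenzaldehyde 9. The aldehyde differentiates the two oxygens: the hydrogen-bonded 2-OH (later O1) stays free and the 5-OH (later the C6 oxygen) is silylated.

## Roads not taken

Alternative 1: Cut C1'=C2' (the most obvious cut). The forward key step would be a Horner–Wadsworth–Emmons or related olefination of the (R)-chroman-2-carbaldehyde A1 with the allylic phosphonate A2.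
- The stereocentre of A1 has to be made in a separate multistep sequence (asymmetric oxidation of an alkene followed by cyclisation and cleavage, or a resolution).
- The anion of A2 is an allyl anion delocalised over C2'–C4', so the C3'=C4' geometry can leak.
- The new C1'=C2' bond comes from a semi-stabilised reagent with imperfect E selectivity.
- Three stereo-elements are handled in three operations; the chosen plan sets C2 and C1'=C2' together and is several steps shorter.

Alternative 2: Cut O1–C2 as an allylic substitution with the diene already in place. The forward key step would be ionisation of the bis-allylic carbonate A3 by a chiral zerovalent palladium catalyst and closure of the phenol on the η3-allyl (asymmetric Tsuji–Trost etherification).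
- The allyl unit C2–C1'–C2' carries different substituents at both termini (CH3/CH2 at C2, H/vinyl at C2'), so π–σ–π interconversion cannot exchange its faces.
- The ligand therefore cannot funnel racemic A3; the reaction would be stereospecific.
- A3 would be needed as one enantiomer and with one C2=C1' geometry, and migration of palladium toward C2'–C4' puts the C3'=C4' geometry at risk.
- The chosen oxypalladation selects the face of an achiral alkene directly and is indifferent to its geometry.

Alternative 3: Cut O1–C2 and C3–C4 together. The forward key step would be an inverse-demand hetero-Diels–Alder reaction of the ortho-quinone methide A4 with the 1,1-disubstituted end of the triene A5.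
- On paper this is the most convergent route.
- The methide carbon is unsubstituted, the alkene is unactivated and C2 is remote from any catalyst-binding site, so no dependable enantiocontrol exists and a resolution would be needed.
- A5 can also react as the 4π partner or at C3'=C4', and A4 oligomerises.
- In the chosen plan the nucleophilic oxygen sits on the chiral metal when the C–O bond forms.

Key step: step 9

Assumption: the sense of induction of the binaphthyl bis(oxazoline) ligand is taken to be that of the parent 2-methyl-2-vinylchroman closure, inferred by analogy and not verified, which calls for the (R,R)-ligand to bring O1 to the Re face of C2; if the sense proves opposite, the (S,S)-antipode is used and nothing else changes.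

## Route

Step 1
Reactants: 1 dihydro-β-ionone [4-(2,6,6-trimethylcyclohex-1-en-1-yl)butan-2-one]
Product: 3 2-(but-3-yn-1-yl)-1,3,3-trimethylcyclohex-1-ene, via enol phosphate 2 (not isolated)
Conditions: LiN(i-Pr)2 (1.1 equiv), THF, −78 °C; ClP(O)(OEt)2, −78 °C to rt; LiN(i-Pr)2 (2.3 equiv), −78 °C to rt; H2O
Reagents that add atoms: none
Why: Kinetic deprotonation of the methyl ketone at CH3, O-phosphorylation to 2 and base-induced elimination of diethyl phosphate give the terminal alkyne (one-pot methyl ketone to alkyne conversion); the tetrasubstituted ring alkene is inert to these conditions.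

Step 2
Reactants: 3 2-(but-3-yn-1-yl)-1,3,3-trimethylcyclohex-1-ene
Product: 6 (3E)-4-methyl-6-(2,6,6-trimethylcyclohex-1-en-1-yl)hex-3-en-1-ol, via alkenylalane 4 (not isolated), via lithium alanate 5 (not isolated)
Conditions: AlMe3 (2 equiv), Cp2ZrCl2 (0.25 equiv), CH2Cl2, 0 °C to rt; volatiles removed, hexane/THF; n-BuLi, −78 to 0 °C; oxirane, −78 °C to rt; aq. HCl
Reagents that add atoms: trimethylaluminium, C[Al](C)C; oxirane, C1CO1
Why: Zirconium-catalysed syn-methylalumination of the terminal alkyne (Negishi carboalumination) puts CH3 on C4' and aluminium on C3' on the same side, which fixes C3'=C4' as E. The ate complex 5 opens oxirane with retention at C3' and adds C2' and C1'.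

Step 3
Reactants: 6 (3E)-4-methyl-6-(2,6,6-trimethylcyclohex-1-en-1-yl)hex-3-en-1-ol
Product: 7 2-[(3E)-6-iodo-3-methylhex-3-en-1-yl]-1,3,3-trimethylcyclohex-1-ene
Conditions: I2, PPh3, imidazole, CH2Cl2, 0 °C to rt
Reagents that add atoms: iodine, II
Why: Appel-type iodination of a primary alcohol by SN2 displacement of the oxyphosphonium group; the neutral, cold conditions leave both alkenes and the E geometry untouched.

Step 4
Reactants: 7 2-[(3E)-6-iodo-3-methylhex-3-en-1-yl]-1,3,3-trimethylcyclohex-1-ene
Product: 8 [(3E)-4-methyl-6-(2,6,6-trimethylcyclohex-1-en-1-yl)hex-3-en-1-yl]triphenylphosphonium iodide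
Conditions: PPh3, MeCN, reflux
Reagents that add atoms: triphenylphosphine, c1ccc(cc1)P(c1ccccc1)c1ccccc1
Why: SN2 quaternisation of triphenylphosphine by a primary homoallylic iodide; the salt should be purified by precipitation.

Step 5
Reactants: 9 2,5-dihydroxybenzaldehyde
Product: 10 2-hydroxy-5-[(triisopropylsilyl)oxy]benzaldehyde
Conditions: i-Pr3SiCl (1.05 equiv), imidazole, CH2Cl2, 0 °C
Reagents that add atoms: chlorotri(propan-2-yl)silane, CC(C)[Si](Cl)(C(C)C)C(C)C
Why: Selective O-silylation; the 2-OH is hydrogen-bonded to and flanked by the aldehyde, so the bulky silyl chloride should take the 5-OH. The triisopropylsilyl group is chosen for its resistance to phenolate-induced silyl transfer and to mild acid later on.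

Step 6
Reactants: 10 2-hydroxy-5-[(triisopropylsilyl)oxy]benzaldehyde
Product: 11 (3E)-4-{2-hydroxy-5-[(triisopropylsilyl)oxy]phenyl}but-3-en-2-one
Conditions: Ph3P=CHC(O)CH3, toluene, 80 °C
Reagents that add atoms: 1-(triphenylphosphoranylidene)propan-2-one, CC(=O)C=P(c1ccccc1)(c1ccccc1)c1ccccc1
Why: Wittig olefination with a stabilised ylide, E-selective and tolerant of the free phenol (the ylide is too weakly basic to be quenched by it); it introduces C3, C2 and the C2 methyl group.

Step 7
Reactants: 11 (3E)-4-{2-hydroxy-5-[(triisopropylsilyl)oxy]phenyl}but-3-en-2-one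
Product: 12 4-{2-hydroxy-5-[(triisopropylsilyl)oxy]phenyl}butan-2-one
Conditions: H2 (1 atm), Pd/C, EtOAc, rt
Reagents that add atoms: none
Why: Catalytic hydrogenation of the conjugated C=C bond; the ketone and the aryl silyl ether are not reduced under these conditions.

Step 8
Reactants: 8 [(3E)-4-methyl-6-(2,6,6-trimethylcyclohex-1-en-1-yl)hex-3-en-1-yl]triphenylphosphonium iodide; 12 4-{2-hydroxy-5-[(triisopropylsilyl)oxy]phenyl}butan-2-one
Product: 15 2-[(3E/Z,6E)-3,7-dimethyl-9-(2,6,6-trimethylcyclohex-1-en-1-yl)nona-3,6-dien-1-yl]-4-[(triisopropylsilyl)oxy]phenol, via phosphonium ylide 13 (not isolated), via potassium phenolate 14 (not isolated)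
Conditions: 8, KN(SiMe3)2, THF, −78 to 0 °C; separately 12, KN(SiMe3)2, THF, −78 °C; combine, −78 °C to rt; aq. NH4Cl
Reagents that add atoms: none
Why: Wittig reaction of a non-stabilised ylide with a methyl ketone forms the C2=C1' bond; pre-forming phenolate 14 with the cheap base keeps the ylide from being spent on the phenol, and the open keto form is favoured over the cyclic hemiketal once the phenol is deprotonated. No control of the new alkene geometry is sought, because the key step removes it, so the geometrical mixture should be used as such; the homoallylic ylide leaves the E-C3'=C4' bond (the 6E alkene) untouched.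

Step 9
Reactants: 15 2-[(3E/Z,6E)-3,7-dimethyl-9-(2,6,6-trimethylcyclohex-1-en-1-yl)nona-3,6-dien-1-yl]-4-[(triisopropylsilyl)oxy]phenol
Product: 17 triisopropyl({(2R)-2-methyl-2-[(1E,3E)-4-methyl-6-(2,6,6-trimethylcyclohex-1-en-1-yl)hexa-1,3-dien-1-yl]chroman-6-yl}oxy)silane, via alkylpalladium trifluoroacetate 16 (not isolated)
Conditions: Pd(OCOCF3)2 (10 mol %), (R,R)-Bn-BOXAX [2,2'-bis(4-benzyl-4,5-dihydrooxazol-2-yl)-1,1'-binaphthyl] (20 mol %), p-benzoquinone (4 equiv), MeOH, rt
Reagents that add atoms: none
Why: Enantioselective Wacker-type oxidative cyclisation, the reaction type established for ortho-alkenylphenols with a trisubstituted alkene that give 2-methyl-2-vinyl chromans and dihydrobenzofurans. The phenol binds to the divalent palladium–bis(oxazoline) complex, the C2=C1' alkene coordinates, and O1 adds to C2 while palladium takes C1' (6-exo-trig oxypalladation, closing the dihydropyran ring) to give 16. C2 is the only new stereocentre and is set by the ligand, which must deliver O1 to the Re face of C2 (priorities C1' > C3 > CH3) to give R. That face is defined by the gem-disubstituted alkene terminus and the two-carbon tether, which are identical in the 3E and 3Z isomers of 15, so both should converge on one configuration while the stereochemistry at C1' is erased. In 16 the carbon C2 has no hydrogen, so syn β-hydride elimination can only take a hydrogen from C2'; this creates C1'=C2' in conjugation with C3'=C4', and the E geometry follows from the conformer that keeps C3' anti to the quaternary C2. p-Benzoquinone takes up the hydride and returns zerovalent palladium to divalent palladium. The step needs O-attack at C2 and not C1' (six- against seven-membered ring, Markovnikov sense), no reaction at C3'=C4' or C1''=C2'' (no nucleophile within reach, tri- and tetrasubstituted) and hydride removal faster than re-addition to the diene; the tether length, the excess oxidant and the silyl-blocked C6 oxygen (no quinone formation) secure these.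

Step 10
Reactants: 17 triisopropyl({(2R)-2-methyl-2-[(1E,3E)-4-methyl-6-(2,6,6-trimethylcyclohex-1-en-1-yl)hexa-1,3-dien-1-yl]chroman-6-yl}oxy)silane
Product: 18 (2R)-2-methyl-2-[(1E,3E)-4-methyl-6-(2,6,6-trimethylcyclohex-1-en-1-yl)hexa-1,3-dien-1-yl]chroman-6-ol
Conditions: n-Bu4NF, THF (degassed), 0 °C; aq. NH4Cl
Reagents that add atoms: none
Why: Fluoride cleavage of the aryl silyl ether; the conditions are neither acidic nor oxidising, so the dienylic O1–C2 bond, the C2 configuration and the diene geometry should be retained, and exclusion of air protects the phenolate.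

## Compound list

1 | dihydro-β-ionone, 4-(2,6,6-trimethylcyclohex-1-en-1-yl)butan-2-one | CC(=O)CCC1=C(C)CCCC1(C)C | starting material
2 | diethyl 4-(2,6,6-trimethylcyclohex-1-en-1-yl)but-1-en-2-yl phosphate | C=C(CCC1=C(C)CCCC1(C)C)OP(=O)(OCC)OCC | intermediate (not isolated)
3 | 2-(but-3-yn-1-yl)-1,3,3-trimethylcyclohex-1-ene | C#CCCC1=C(C)CCCC1(C)C | intermediate
4 | dimethyl[(1E)-2-methyl-4-(2,6,6-trimethylcyclohex-1-en-1-yl)but-1-en-1-yl]alane | C[Al](C)/C=C(\C)CCC1=C(C)CCCC1(C)C | intermediate (not isolated)
5 | lithium butyl(dimethyl)[(1E)-2-methyl-4-(2,6,6-trimethylcyclohex-1-en-1-yl)but-1-en-1-yl]alanate | [Li+].CCCC[Al-](C)(C)/C=C(\C)CCC1=C(C)CCCC1(C)C | intermediate (not isolated)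
6 | (3E)-4-methyl-6-(2,6,6-trimethylcyclohex-1-en-1-yl)hex-3-en-1-ol | OCC/C=C(\C)CCC1=C(C)CCCC1(C)C | intermediate
7 | 2-[(3E)-6-iodo-3-methylhex-3-en-1-yl]-1,3,3-trimethylcyclohex-1-ene | ICC/C=C(\C)CCC1=C(C)CCCC1(C)C | intermediate
8 | [(3E)-4-methyl-6-(2,6,6-trimethylcyclohex-1-en-1-yl)hex-3-en-1-yl]triphenylphosphonium iodide | [I-].C(C/C=C(\C)CCC1=C(C)CCCC1(C)C)[P+](c1ccccc1)(c1ccccc1)c1ccccc1 | intermediate
9 | 2,5-dihydroxybenzaldehyde | O=Cc1cc(O)ccc1O | starting material
10 | 2-hydroxy-5-[(triisopropylsilyl)oxy]benzaldehyde | O=Cc1cc(O[Si](C(C)C)(C(C)C)C(C)C)ccc1O | intermediate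
11 | (3E)-4-{2-hydroxy-5-[(triisopropylsilyl)oxy]phenyl}but-3-en-2-one | CC(=O)/C=C/c1cc(O[Si](C(C)C)(C(C)C)C(C)C)ccc1O | intermediate
12 | 4-{2-hydroxy-5-[(triisopropylsilyl)oxy]phenyl}butan-2-one | CC(=O)CCc1cc(O[Si](C(C)C)(C(C)C)C(C)C)ccc1O | intermediate
13 | [(3E)-4-methyl-6-(2,6,6-trimethylcyclohex-1-en-1-yl)hex-3-en-1-ylidene]triphenylphosphorane | C(C/C=C(\C)CCC1=C(C)CCCC1(C)C)=P(c1ccccc1)(c1ccccc1)c1ccccc1 | intermediate (not isolated)
14 | potassium 2-(3-oxobutyl)-4-[(triisopropylsilyl)oxy]phenolate | [K+].CC(=O)CCc1cc(O[Si](C(C)C)(C(C)C)C(C)C)ccc1[O-] | intermediate (not isolated)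
15 | 2-[(3E/Z,6E)-3,7-dimethyl-9-(2,6,6-trimethylcyclohex-1-en-1-yl)nona-3,6-dien-1-yl]-4-[(triisopropylsilyl)oxy]phenol (mixture at the 3-alkene, 6E defined) | CC(CCc1cc(O[Si](C(C)C)(C(C)C)C(C)C)ccc1O)=CC/C=C(\C)CCC1=C(C)CCCC1(C)C | intermediate
16 | σ-alkylpalladium trifluoroacetate from oxypalladation of 15 (C2 as in 17, C1' either configuration, chiral ligand omitted) | C[C@@]1(CCc2cc(O[Si](C(C)C)(C(C)C)C(C)C)ccc2O1)C(C/C=C(\C)CCC1=C(C)CCCC1(C)C)[Pd]OC(=O)C(F)(F)F | intermediate (not isolated)
17 | triisopropyl({(2R)-2-methyl-2-[(1E,3E)-4-methyl-6-(2,6,6-trimethylcyclohex-1-en-1-yl)hexa-1,3-dien-1-yl]chroman-6-yl}oxy)silane | CC1=C(CC/C(C)=C/C=C/[C@@]2(C)CCc3cc(O[Si](C(C)C)(C(C)C)C(C)C)ccc3O2)C(C)(C)CCC1 | intermediate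
18 | (2R)-2-methyl-2-[(1E,3E)-4-methyl-6-(2,6,6-trimethylcyclohex-1-en-1-yl)hexa-1,3-dien-1-yl]chroman-6-ol | CC1=C(CC/C(C)=C/C=C/[C@@]2(C)CCc3cc(O)ccc3O2)C(C)(C)CCC1 | target

## Step count and risks

Total: 10 steps. Longest linear sequence: 7 steps (1, 2, 3, 4, 8, 9, 10 from dihydro-β-ionone 1); the aryl branch is steps 5–7.

Step 9 (key step). Three processes are most likely to go wrong.
- The two alkene isomers of 15 may be discriminated with unequal facial selectivity, because the C1' substituent sits differently in the two ligand-bound alkene complexes; this would erode the enantiomeric purity.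
- The palladium hydride may re-add to the newly formed diene before the quinone removes it, leading to double-bond migration or capture of the resulting allyl species by methanol.
- Trifluoroacetic acid released by the catalyst may ionise the dienylic O1–C2 bond of the product.

The fallback separates ring closure from diene construction. It sets out from 12 (and from 3 for the chain) and comes back at 17. Wittig reaction of 12 with ethylidenetriphenylphosphorane should give the ethylidene phenol F1 as a geometrical mixture. The same catalyst system, now on the exact parent substrate type, should close it to the (R)-2-methyl-2-vinylchroman F2. Iodinolysis of alane 4 (from 3) should give the (E)-alkenyl iodide F3. A Heck reaction of F2 with F3 [Pd(OAc)2, K2CO3, n-Bu4NCl, DMF] should then add C3' to C2' and eliminate toward C1'=C2', since C2 has no hydrogen, to give 17.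

Step 8. Olefination may stall because the ketone is present as a phenolate in equilibrium with its closed hemiketal form, and proton exchange can consume the valuable ylide; phenolate-induced silyl transfer is a lesser concern with the triisopropylsilyl group. The fallback moves the olefination to a neutral ether. It sets out from 12 and comes back at 15. O-Allylation of 12 (allyl bromide, K2CO3, acetone) should give the allyl ether F4. Wittig reaction with 13 should give the allyl-protected diene F5. Deallylation with Pd(PPh3)4 (zerovalent palladium) and morpholine should release 15 without acid.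

Step 2. Transfer of the alkenyl group from alanate 5 to oxirane may be incomplete, because butyl or methyl transfer and protonolysis of the alkenyl–aluminium bond compete. The fallback replaces carbometalation by carbonyl olefination and also bypasses step 1. It sets out from 1 and comes back at ylide 13. Horner–Wadsworth–Emmons reaction of 1 with triethyl phosphonoacetate should give the (E)-ester F6 after chromatographic removal of its geometrical isomer. Reduction with i-Bu2AlH should give the allylic alcohol F7, and PBr3 the allylic bromide F8. Alkylation of methylenetriphenylphosphorane with F8 should give the phosphonium bromide F9, the bromide counterpart of 8. Deprotonation with KN(SiMe3)2 gives 13 for step 8.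

## Further compounds

F1 | step 9 | 2-[(3E/Z)-3-methylpent-3-en-1-yl]-4-[(triisopropylsilyl)oxy]phenol | CC=C(C)CCc1cc(O[Si](C(C)C)(C(C)C)C(C)C)ccc1O
F2 | step 9 | triisopropyl{[(2R)-2-methyl-2-vinylchroman-6-yl]oxy}silane | C=C[C@@]1(C)CCc2cc(O[Si](C(C)C)(C(C)C)C(C)C)ccc2O1
F3 | step 9 | 2-[(3E)-4-iodo-3-methylbut-3-en-1-yl]-1,3,3-trimethylcyclohex-1-ene | I/C=C(\C)CCC1=C(C)CCCC1(C)C
F4 | step 8 | 4-{2-(allyloxy)-5-[(triisopropylsilyl)oxy]phenyl}butan-2-one | CC(=O)CCc1cc(O[Si](C(C)C)(C(C)C)C(C)C)ccc1OCC=C
F5 | step 8 | {4-(allyloxy)-3-[(3E/Z,6E)-3,7-dimethyl-9-(2,6,6-trimethylcyclohex-1-en-1-yl)nona-3,6-dien-1-yl]phenoxy}triisopropylsilane | CC(CCc1cc(O[Si](C(C)C)(C(C)C)C(C)C)ccc1OCC=C)=CC/C=C(\C)CCC1=C(C)CCCC1(C)C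
F6 | step 2 | ethyl (2E)-3-methyl-5-(2,6,6-trimethylcyclohex-1-en-1-yl)pent-2-enoate | CCOC(=O)/C=C(\C)CCC1=C(C)CCCC1(C)C
F7 | step 2 | (2E)-3-methyl-5-(2,6,6-trimethylcyclohex-1-en-1-yl)pent-2-en-1-ol | OC/C=C(\C)CCC1=C(C)CCCC1(C)C
F8 | step 2 | 2-[(3E)-5-bromo-3-methylpent-3-en-1-yl]-1,3,3-trimethylcyclohex-1-ene | BrC/C=C(\C)CCC1=C(C)CCCC1(C)C
F9 | step 2 | [(3E)-4-methyl-6-(2,6,6-trimethylcyclohex-1-en-1-yl)hex-3-en-1-yl]triphenylphosphonium bromide | [Br-].C(C/C=C(\C)CCC1=C(C)CCCC1(C)C)[P+](c1ccccc1)(c1ccccc1)c1ccccc1
A1 | alternative 1 | (2R)-2-methyl-6-[(triisopropylsilyl)oxy]chromane-2-carbaldehyde | O=C[C@@]1(C)CCc2cc(O[Si](C(C)C)(C(C)C)C(C)C)ccc2O1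
A2 | alternative 1 | diethyl [(2E)-3-methyl-5-(2,6,6-trimethylcyclohex-1-en-1-yl)pent-2-en-1-yl]phosphonate | CCOP(=O)(OCC)C/C=C(\C)CCC1=C(C)CCCC1(C)C
A3 | alternative 2 | (3E,6E)-1-{2-hydroxy-5-[(triisopropylsilyl)oxy]phenyl}-3,7-dimethyl-9-(2,6,6-trimethylcyclohex-1-en-1-yl)nona-3,6-dien-5-yl methyl carbonate | COC(=O)OC(/C=C(\C)CCc1cc(O[Si](C(C)C)(C(C)C)C(C)C)ccc1O)/C=C(\C)CCC1=C(C)CCCC1(C)C
A4 | alternative 3 | 6-methylidene-4-[(triisopropylsilyl)oxy]cyclohexa-2,4-dien-1-one | C=C1C=C(O[Si](C(C)C)(C(C)C)C(C)C)C=CC1=O
A5 | alternative 3 | 2-[(3E,5E)-3,7-dimethylocta-3,5,7-trien-1-yl]-1,3,3-trimethylcyclohex-1-ene | C=C(C)/C=C/C=C(\C)CCC1=C(C)CCCC1(C)C
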